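## Retrosynthetic overview

1. Feature: in the butenolide (O1, C2=O, C3-OH, C4-aryl, C5) the quaternary carbon C5 carries both the ring oxygen O1 and the benzylic carbon C6H2. O1 and the chroman aryl group therefore sit on the two carbons of a latent C5=C6 acrylate lying cis to the C2 carboxyl across C3=C4 (chroman atoms are primed).
2. Key disconnection: O1-C5 and C6-aryl are cut together, which gives dienoic acid 12 and chroman-6-diazonium salt 22. A copper/bis(oxazoline) radical oxyarylation joins them, closes the butenolide and sets C5.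
3. Acid 12 comes from crossed Claisen acylation (C3-C4), chelate-controlled enol triflation (fixes the C3=C4 geometry), Stille coupling with an alpha-stannyl acrylate (C4-C5), and tert-butyl ester acidolysis.
4. Salt 22 comes from 4-nitrophenol by a propargyl ether Claisen cascade (pyran ring), Jacobsen-Katsuki epoxidation (sets C3' as S), hydrogenation (benzylic C-O and NO2), silylation and diazotisation.
5. Ring order: dihydropyran ring (step 9), then butenolide (step 14). The end game is desilylation followed by hydrogenolysis of the two benzyl ethers.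

Key step: step 14

Assumption: the ligand is taken as the enantiomer that gives the (5R) product. The sense of induction for this new radical class cannot be derived safely from precedent, but both enantiomers are equally available and the one that proves to deliver this product is used with no other change.

## Route

Step 1
Reactants: 1 benzyloxyacetic acid
Product: 2 tert-butyl 2-(benzyloxy)acetate
Conditions: tert-butyl 2,2,2-trichloroacetimidate (2 equiv), CH2Cl2/cyclohexane, rt
Reagents that add atoms: tert-butyl 2,2,2-trichloroacetimidate, CC(C)(C)OC(=N)C(Cl)(Cl)Cl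
Why: Imidate esterification, in which the carboxylic acid protonates the imidate and is O-alkylated by the tert-butyl group, works under near-neutral conditions that leave the benzyl ether alone.

Step 2
Reactants: 3 4-(benzyloxy)benzoic acid
Product: 4 4-(benzyloxy)benzoyl chloride
Conditions: (COCl)2, DMF (cat.), CH2Cl2, 0 °C to rt; evaporation
Reagents that add atoms: oxalyl chloride, O=C(Cl)C(=O)Cl
Why: DMF-catalysed acid chloride formation is routine for benzoic acids, and the aryl benzyl ether is inert to it.

Step 3
Reactants: 2 tert-butyl 2-(benzyloxy)acetate (2 equiv); 4 4-(benzyloxy)benzoyl chloride (1 equiv)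
Product: 6 tert-butyl 2-(benzyloxy)-3-[4-(benzyloxy)phenyl]-3-oxopropanoate (racemic), via lithium enolate 5 (not isolated)
Conditions: LiN(iPr)2 (2 equiv), THF, -78 °C; then 4, -78 to -20 °C; aq NH4Cl
Reagents that add atoms: none
Why: In this crossed Claisen acylation the preformed enolate 5 is C-acylated by the non-enolisable aroyl chloride, the second equivalent of 5 takes up the acidic proton of 6, and the bulky ester holds back self-condensation; the racemic C2 centre is erased in step 4.

Step 4
Reactants: 6 tert-butyl 2-(benzyloxy)-3-[4-(benzyloxy)phenyl]-3-oxopropanoate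
Product: 8 tert-butyl (E)-2-(benzyloxy)-3-[4-(benzyloxy)phenyl]-3-(trifluoromethylsulfonyloxy)prop-2-enoate (OTf cis to CO2tBu), via chelated enolate 7 (not isolated)
Conditions: LiOTf, Et3N, CH2Cl2, 0 °C; then Tf2O, -78 to 0 °C
Reagents that add atoms: triflic anhydride, O=S(=O)(OS(=O)(=O)C(F)(F)F)C(F)(F)F
Why: In this chelation-controlled enol triflation of a 2-substituted beta-keto ester, lithium ties the enolate oxygen and the ester carbonyl of 7 into a six-membered chelate, so O-sulfonylation fixes OTf cis to CO2tBu, the relation that later puts the carboxyl next to C5; the geometry is to be confirmed by NOE or X-ray and any minor isomer removed by chromatography.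

Step 5
Reactants: 9 methyl propiolate
Product: 10 methyl 2-(tributylstannyl)acrylate
Conditions: Bu3SnH, Pd(PPh3)4 (2 mol%), THF, 0 °C to rt
Reagents that add atoms: tributyltin hydride, CCCC[SnH](CCCC)CCCC
Why: Palladium-catalysed syn-hydrostannation of an alkynoate places hydrogen on the beta carbon and tin on the carbon alpha to the ester, which gives the 1-substituted vinylstannane.

Step 6
Reactants: 8 enol triflate; 10 methyl 2-(tributylstannyl)acrylate
Product: 11 tert-butyl (2E)-2-(benzyloxy)-3-[4-(benzyloxy)phenyl]-4-(methoxycarbonyl)penta-2,4-dienoate (CO2tBu cis to the acrylate unit)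
Conditions: Pd(PPh3)4 (10 mol%), CuCl, LiCl, DMSO (degassed), BHT (trace), 60 °C
Reagents that add atoms: none
Why: Stille coupling of an electron-poor vinyl triflate proceeds with retention of alkene geometry, CuCl/LiCl speeds the transmetalation of the sluggish 1-substituted vinylstannane, and the fully substituted terminus C3 keeps 11 out of the s-cis conformation and so holds back Diels-Alder dimerisation.

Step 7
Reactants: 11 diene diester
Product: 12 (2E)-2-(benzyloxy)-3-[4-(benzyloxy)phenyl]-4-(methoxycarbonyl)penta-2,4-dienoic acid (carboxyl cis to the acrylate unit)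
Conditions: CF3CO2H/CH2Cl2 (1:4), 0 °C to rt; stored cold with BHT and used soon
Reagents that add atoms: none
Why: Acidolysis of the tert-butyl ester (E1 loss of the tert-butyl cation) is selective because the methyl ester and the benzyl ethers need harsher acid and the alkoxydiene is deactivated toward protonation by its two carbonyl groups.

Step 8
Reactants: 13 4-nitrophenol; 14 3-chloro-3-methylbut-1-yne
Product: 15 1-[(2-methylbut-3-yn-2-yl)oxy]-4-nitrobenzene
Conditions: DBU, CuCl2·2H2O (cat.), MeCN, 0 °C
Reagents that add atoms: none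
Why: Copper-catalysed propargylic etherification accepts the tertiary propargylic chloride and the weakly nucleophilic nitrophenoxide at low temperature.

Step 9
Reactants: 15 aryl propargyl ether
Product: 18 2,2-dimethyl-6-nitro-2H-chromene, via allenylphenol 16 (not isolated), via quinone methide 17 (not isolated)
Conditions: o-dichlorobenzene, 180 °C
Reagents that add atoms: none
Why: In this aromatic propargyl Claisen cascade, a [3,3] shift with tautomerisation gives 16, a 1,5-hydrogen shift gives 17, and oxa-6π electrocyclisation closes the pyran ring, the para nitro group leaving two equivalent ortho positions.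

Step 10
Reactants: 18 2,2-dimethyl-6-nitro-2H-chromene
Product: 19 (3S,4S)-3,4-epoxy-2,2-dimethyl-6-nitrochroman
Conditions: [(S,S)-N,N'-bis(3,5-di-tert-butylsalicylidene)cyclohexane-1,2-diaminato]MnCl (3 mol%), aq NaOCl (pH 11.3), 4-phenylpyridine N-oxide (cat.), CH2Cl2, 0 °C; recrystallisation
Reagents that add atoms: sodium hypochlorite, [Na+].[O-]Cl
Why: 2,2-Dimethylchromenes are the best substrate class for the Jacobsen-Katsuki epoxidation, and the (S,S)-salen ligand directs oxygen transfer to the alkene face that gives the (3S,4S)-epoxide, which sets C3' of the target.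

Step 11
Reactants: 19 (3S,4S)-epoxide
Product: 20 (3S)-6-amino-2,2-dimethylchroman-3-ol
Conditions: H2 (3 atm), 10% Pd/C, EtOAc, rt
Reagents that add atoms: none
Why: Catalytic hydrogenation reduces the nitro group and, as a benzylic epoxide hydrogenolysis, cleaves only the strained C4'-O bond, so the C3'-O bond and its (S) configuration stay untouched.

Step 12
Reactants: 20 (3S)-6-amino-2,2-dimethylchroman-3-ol
Product: 21 (3S)-3-(tert-butyldimethylsilyloxy)-2,2-dimethylchroman-6-amine
Conditions: TBSCl (1.5 equiv), imidazole (3 equiv), DMF, 45 °C; aqueous work-up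
Reagents that add atoms: tert-butyldimethylsilyl chloride, CC(C)(C)[Si](C)(C)Cl
Why: Imidazole-promoted silyl ether formation is O-selective because anilines are not lastingly silylated under these conditions and any N-Si bond is hydrolysed on work-up.

Step 13
Reactants: 21 silyloxy chromanamine
Product: 22 (3S)-3-(tert-butyldimethylsilyloxy)-2,2-dimethylchroman-6-diazonium tetrafluoroborate
Conditions: NOBF4 (1.05 equiv), MeCN, -40 to 0 °C; precipitation with cold Et2O/pentane; stored at -20 °C in the dark
Reagents that add atoms: nitrosonium tetrafluoroborate, N#[O+].F[B-](F)(F)F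
Why: Diazotisation with a preformed nitrosonium salt under aprotic, acid-free conditions gives the isolable tetrafluoroborate directly and spares the silyl ether, which aqueous HBF4 would endanger.

Step 14
Reactants: 12 dienoic acid; 22 chroman-6-diazonium tetrafluoroborate (1.5 equiv)
Product: 25 methyl (2R)-4-(benzyloxy)-3-[4-(benzyloxy)phenyl]-2-{[(3S)-3-(tert-butyldimethylsilyloxy)-2,2-dimethylchroman-6-yl]methyl}-5-oxo-2,5-dihydrofuran-2-carboxylate, via aryl radical 23 (not isolated), via C5 radical 24 (not isolated)
Conditions: Cu(MeCN)4PF6 (10 mol%), 2,2'-(propane-2,2-diyl)bis(4-tert-butyl-4,5-dihydro-1,3-oxazole) (12 mol%, enantiomer giving the (R) configuration at C5), 2,6-di-tert-butylpyridine (1.5 equiv), EtOAc, rt, argon; 22 added in portions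
Reagents that add atoms: none
Why: Proposed new method: Ligated Cu(MeCN)4PF6 (monovalent copper) gives one electron to 22, N2 departs, and the nucleophilic alkoxyaryl radical 23 attacks the unsubstituted, ester-activated terminus C6 of 12 as in a Meerwein arylation, which makes the C6-aryl bond and leaves the tertiary radical 24 at C5, delocalised over C5-C4-C3 between an ester acceptor and a benzyloxy donor. The divalent copper so produced holds the carboxylate that 2,6-di-tert-butylpyridine sets free, intercepts 24 at C5 (formally reaching trivalent copper) and forms O1-C5 by C-O reductive elimination, which returns monovalent copper and keeps the cycle redox-neutral. The closest known reaction type is the copper/bis(oxazoline)-catalysed enantioselective radical oxyarylation and oxytrifluoromethylation of 4-arylpent-4-enoic acids, which runs through benzylic radicals on a saturated tether, so the alpha-ester allyl-type radical and the sp2 tether are the untested elements. The butenolide closes in the 5-exo mode with respect to C5=C6, and no other ring size competes because the (E)-C3=C4 bond fixes the carboxyl cis to C5 and bonding at C3 would give a three-membered ring. The C5 configuration is decided by the twofold-symmetric ligand around copper in the capture and C-O-forming event, the distant C3' centre being a spectator, so the minor C5 epimer is a diastereomer that chromatography can remove. The step needs site selectivity (terminal acrylate carbon against the tetrasubstituted C3=C4 bond), chemoselectivity over chain growth, hydrogen abstraction, azo coupling and 6-endo oxa-Michael closure (halide-free counter-ions, portionwise 22, a hindered non-nucleophilic base, benzyl caps on phenol and enol) and face selectivity (ligand).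

Step 15
Reactants: 25 protected lactone
Product: 26 methyl (2R)-4-(benzyloxy)-3-[4-(benzyloxy)phenyl]-2-{[(3S)-3-hydroxy-2,2-dimethylchroman-6-yl]methyl}-5-oxo-2,5-dihydrofuran-2-carboxylate
Conditions: HF·pyridine, THF, 0 °C to rt (polypropylene vessel)
Reagents that add atoms: none
Why: Fluoride-driven Si-O cleavage under buffered, weakly acidic conditions is preferred to basic fluoride sources so that the methyl ester and the lactone are not attacked.

Step 16
Reactants: 26 di-O-benzyl butyrolactone V
Product: 27 butyrolactone V
Conditions: H2 (1 atm), 10% Pd/C, EtOAc/MeOH, rt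
Reagents that add atoms: none
Why: Hydrogenolysis cleaves the aryl and the enol benzyl ethers, as known for O-benzylated enediol lactones of the ascorbic acid type, while the tetrasubstituted C3=C4 bond and the quaternary C5-O1 bond are too hindered to react at balloon pressure.

## Compound list

1 | benzyloxyacetic acid | OC(=O)COCc1ccccc1 | starting material
2 | tert-butyl 2-(benzyloxy)acetate | CC(C)(C)OC(=O)COCc1ccccc1 | intermediate
3 | 4-(benzyloxy)benzoic acid | OC(=O)c1ccc(OCc2ccccc2)cc1 | starting material
4 | 4-(benzyloxy)benzoyl chloride | ClC(=O)c1ccc(OCc2ccccc2)cc1 | intermediate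
5 | lithium enolate of 2 (not isolated) | [Li+].CC(C)(C)OC([O-])=COCc1ccccc1 | intermediate
6 | tert-butyl 2-(benzyloxy)-3-[4-(benzyloxy)phenyl]-3-oxopropanoate, racemic | CC(C)(C)OC(=O)C(OCc1ccccc1)C(=O)c1ccc(OCc2ccccc2)cc1 | intermediate
7 | chelated lithium enolate of 6, enolate O cis to CO2tBu (not isolated) | [Li+].CC(C)(C)OC(=O)/C(OCc1ccccc1)=C(\[O-])c1ccc(OCc2ccccc2)cc1 | intermediate
8 | tert-butyl (E)-2-(benzyloxy)-3-[4-(benzyloxy)phenyl]-3-(trifluoromethylsulfonyloxy)prop-2-enoate, OTf cis to CO2tBu | CC(C)(C)OC(=O)/C(OCc1ccccc1)=C(/c1ccc(OCc2ccccc2)cc1)OS(=O)(=O)C(F)(F)F | intermediate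
9 | methyl propiolate | C#CC(=O)OC | starting material
10 | methyl 2-(tributylstannyl)acrylate | C=C(C(=O)OC)[Sn](CCCC)(CCCC)CCCC | intermediate
11 | tert-butyl (2E)-2-(benzyloxy)-3-[4-(benzyloxy)phenyl]-4-(methoxycarbonyl)penta-2,4-dienoate | CC(C)(C)OC(=O)/C(OCc1ccccc1)=C(/c1ccc(OCc2ccccc2)cc1)C(=C)C(=O)OC | intermediate
12 | (2E)-2-(benzyloxy)-3-[4-(benzyloxy)phenyl]-4-(methoxycarbonyl)penta-2,4-dienoic acid, carboxyl cis to the acrylate unit | OC(=O)/C(OCc1ccccc1)=C(/c1ccc(OCc2ccccc2)cc1)C(=C)C(=O)OC | intermediate
13 | 4-nitrophenol | Oc1ccc(cc1)[N+](=O)[O-] | starting material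
14 | 3-chloro-3-methylbut-1-yne | CC(C)(Cl)C#C | starting material
15 | 1-[(2-methylbut-3-yn-2-yl)oxy]-4-nitrobenzene | C#CC(C)(C)Oc1ccc(cc1)[N+](=O)[O-] | intermediate
16 | 2-(3-methylbuta-1,2-dien-1-yl)-4-nitrophenol (not isolated) | CC(C)=C=Cc1cc(ccc1O)[N+](=O)[O-] | intermediate
17 | 6-(3-methylbut-2-en-1-ylidene)-4-nitrocyclohexa-2,4-dien-1-one (not isolated) | O=C1C=CC([N+](=O)[O-])=CC1=CC=C(C)C | intermediate
18 | 2,2-dimethyl-6-nitro-2H-chromene | CC1(C)C=Cc2cc(ccc2O1)[N+](=O)[O-] | intermediate
19 | (3S,4S)-3,4-epoxy-2,2-dimethyl-6-nitrochroman | O=[N+]([O-])c1ccc2c(c1)[C@@H]1O[C@@H]1C(C)(C)O2 | intermediate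
20 | (3S)-6-amino-2,2-dimethylchroman-3-ol | Nc1ccc2c(c1)C[C@H](O)C(C)(C)O2 | intermediate
21 | (3S)-3-(tert-butyldimethylsilyloxy)-2,2-dimethylchroman-6-amine | Nc1ccc2c(c1)C[C@H](O[Si](C)(C)C(C)(C)C)C(C)(C)O2 | intermediate
22 | (3S)-3-(tert-butyldimethylsilyloxy)-2,2-dimethylchroman-6-diazonium tetrafluoroborate | N#[N+]c1ccc2c(c1)C[C@H](O[Si](C)(C)C(C)(C)C)C(C)(C)O2.F[B-](F)(F)F | intermediate
23 | (3S)-3-(tert-butyldimethylsilyloxy)-2,2-dimethylchroman-6-yl radical (not isolated) | [c]1ccc2c(c1)C[C@H](O[Si](C)(C)C(C)(C)C)C(C)(C)O2 | intermediate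
24 | tertiary C5 radical from addition of 23 to C6 of 12, carboxyl cis to C5 (not isolated) | COC(=O)[C](Cc1ccc2c(c1)C[C@H](O[Si](C)(C)C(C)(C)C)C(C)(C)O2)/C(c1ccc(OCc2ccccc2)cc1)=C(/OCc1ccccc1)C(O)=O | intermediate
25 | methyl (2R)-4-(benzyloxy)-3-[4-(benzyloxy)phenyl]-2-{[(3S)-3-(tert-butyldimethylsilyloxy)-2,2-dimethylchroman-6-yl]methyl}-5-oxo-2,5-dihydrofuran-2-carboxylate | COC(=O)[C@]1(Cc2ccc3c(c2)C[C@H](O[Si](C)(C)C(C)(C)C)C(C)(C)O3)OC(=O)C(OCc2ccccc2)=C1c1ccc(OCc2ccccc2)cc1 | intermediate
26 | methyl (2R)-4-(benzyloxy)-3-[4-(benzyloxy)phenyl]-2-{[(3S)-3-hydroxy-2,2-dimethylchroman-6-yl]methyl}-5-oxo-2,5-dihydrofuran-2-carboxylate | COC(=O)[C@]1(Cc2ccc3c(c2)C[C@H](O)C(C)(C)O3)OC(=O)C(OCc2ccccc2)=C1c1ccc(OCc2ccccc2)cc1 | intermediate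
27 | butyrolactone V, methyl (2R)-4-hydroxy-2-{[(3S)-3-hydroxy-2,2-dimethylchroman-6-yl]methyl}-3-(4-hydroxyphenyl)-5-oxo-2,5-dihydrofuran-2-carboxylate | COC(=O)[C@]1(Cc2ccc3c(c2)C[C@H](O)C(C)(C)O3)OC(=O)C(O)=C1c1ccc(O)cc1 | target

## Step count

Total step count: 16.
Longest linear sequence: 9 steps (steps 8 to 16, from 4-nitrophenol). The acid branch needs 5 linear steps to reach 12.

## Steps most likely to fail

**1. Step 14.**

- What may go wrong:
  - Capture of the electron-poor, delocalised C5 radical by divalent copper may be too slow. Chain growth, hydrogen abstraction or outer-sphere oxidation with loss of face selectivity could then take over.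
  - Rotation about C3-C4 in the allyl-type radical could move the carboxyl away from C5.
- Fallback (known chemistry, from 12 and 22, back at 25): the two bonds are made one after the other.
  - A classical Meerwein bromoarylation of 12 with 22 (CuBr cat., LiBr, acetone/water, rt) relies on bromine-atom transfer from divalent copper bromide to the alpha-ester radical, which is the usual fate of such radicals.
  - It should give (2E)-2-(benzyloxy)-3-[4-(benzyloxy)phenyl]-4-bromo-5-[(3S)-3-(tert-butyldimethylsilyloxy)-2,2-dimethylchroman-6-yl]-4-(methoxycarbonyl)pent-2-enoic acid F1 as a mixture of C-Br epimers.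
  - NaHCO3 in DMF then lets the cis carboxylate displace the tertiary allylic bromide (gamma-halo acid lactonisation). This gives 25 together with its (2S)-epimer at the lactone carbon F2.
  - Because C3' is fixed, the two are diastereomers and are parted by preparative HPLC.

**2. Step 6.**

- What may go wrong: transmetalation onto the crowded, tetrasubstituted vinylpalladium species may be slow. Destannylation or homocoupling of 10 and leakage of the alkene geometry could then compete.
- Fallback (from 8, back at 11): a slim sp carbon is coupled first and the acrylate is built afterwards.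
  - Sonogashira coupling of 8 with ethynyltrimethylsilane (PdCl2(PPh3)2, CuI, Et3N, DMF, rt) should give tert-butyl 2-(benzyloxy)-3-[4-(benzyloxy)phenyl]-5-(trimethylsilyl)pent-2-en-4-ynoate (ester cis to the alkyne) F3.
  - K2CO3 in MeOH frees the terminal enyne tert-butyl 2-(benzyloxy)-3-[4-(benzyloxy)phenyl]pent-2-en-4-ynoate F4.
  - Branched-selective palladium-catalysed methoxycarbonylation of the terminal alkyne (Pd(OAc)2, 2-(diphenylphosphino)pyridine, MeSO3H cat., CO, MeOH, 50 °C) turns C≡CH into C(=CH2)CO2Me, which is 11.

**3. Step 7.**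

- What may go wrong: the alkoxydiene may be protonated at C6 and lactonise prematurely. The enol benzyl group may be lost to acid, or the electron-rich ring may be tert-butylated.
- Fallback (from 8, back at 12): the order of events is reversed so that the diene never meets strong acid.
  - CF3CO2H/CH2Cl2 acts on the acid-stable triflate 8 to give (E)-2-(benzyloxy)-3-[4-(benzyloxy)phenyl]-3-(trifluoromethylsulfonyloxy)prop-2-enoic acid F5.
  - The Stille coupling with 10 is then run on its diisopropylethylammonium salt (Pd(PPh3)4, CuCl, LiCl, DMSO, 60 °C). Free carboxylates are tolerated in this coupling.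
  - Mild acidic work-up delivers 12 directly.

Further compounds
F1 | step 14 | (2E)-2-(benzyloxy)-3-[4-(benzyloxy)phenyl]-4-bromo-5-[(3S)-3-(tert-butyldimethylsilyloxy)-2,2-dimethylchroman-6-yl]-4-(methoxycarbonyl)pent-2-enoic acid, C4 epimers | OC(=O)/C(OCc1ccccc1)=C(/c1ccc(OCc2ccccc2)cc1)C(Br)(Cc1ccc2c(c1)C[C@H](O[Si](C)(C)C(C)(C)C)C(C)(C)O2)C(=O)OC
F2 | step 14 | methyl (2S)-4-(benzyloxy)-3-[4-(benzyloxy)phenyl]-2-{[(3S)-3-(tert-butyldimethylsilyloxy)-2,2-dimethylchroman-6-yl]methyl}-5-oxo-2,5-dihydrofuran-2-carboxylate | COC(=O)[C@@]1(Cc2ccc3c(c2)C[C@H](O[Si](C)(C)C(C)(C)C)C(C)(C)O3)OC(=O)C(OCc2ccccc2)=C1c1ccc(OCc2ccccc2)cc1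
F3 | step 6 | tert-butyl 2-(benzyloxy)-3-[4-(benzyloxy)phenyl]-5-(trimethylsilyl)pent-2-en-4-ynoate, ester cis to the alkyne | CC(C)(C)OC(=O)/C(OCc1ccccc1)=C(/c1ccc(OCc2ccccc2)cc1)C#C[Si](C)(C)C
F4 | step 6 | tert-butyl 2-(benzyloxy)-3-[4-(benzyloxy)phenyl]pent-2-en-4-ynoate, ester cis to the alkyne | CC(C)(C)OC(=O)/C(OCc1ccccc1)=C(/c1ccc(OCc2ccccc2)cc1)C#C
F5 | step 7 | (E)-2-(benzyloxy)-3-[4-(benzyloxy)phenyl]-3-(trifluoromethylsulfonyloxy)prop-2-enoic acid | OC(=O)/C(OCc1ccccc1)=C(/c1ccc(OCc2ccccc2)cc1)OS(=O)(=O)C(F)(F)F
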